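The readings stem from a simulated flask for an exercise, and the scatter is random.

Amber charged 0.80 equiv of nucleophile, and its target stood near 67.7% from 8.00 h on. Those two numbers carry this reckoning.

| setting | teal | amber | dawn | spring |
|---|---|---|---|---|
| electrophile | 1.5 M | 1.5 M | 1.5 M | 1.5 M |
| nucleophile | 0.80 equiv | 0.80 equiv | 0.800 equiv | 0.800 equiv |
| scavenger | 0.42 equiv | 1.1 equiv | 0.800 equiv | 1.20 equiv |
| remark | run made earlier | run made earlier |  |  |
| time |  |  | 40 h | 40 h |

| run | time / h | electrophile / % | target / % |
|---|---|---|---|
| teal | 1.00 | 61.8 | 38.0 |
| teal | 3.00 | 50.8 | 48.4 |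
| teal | 6.00 | 43.2 | 55.8 |
| teal | 8.00 | 40.9 | 58.3 |
| teal | 12.0 | 37.6 | 60.8 |
| teal | 15.0 | 37.0 | 61.4 |
| teal | 20.0 | 34.6 | 63.0 |
| amber | 1.50 | 54.9 | 45.5 |
| amber | 2.50 | 47.7 | 53.5 |
| amber | 4.00 | 40.2 | 59.9 |
| amber | 6.00 | 34.6 | 64.9 |
| amber | 8.00 | 31.9 | 67.6 |
| amber | 12.0 | 32.1 | 68.2 |
| amber | 20.0 | 31.5 | 67.7 |

(standard deviation of a reading: 0.5 percentage points)

1. part of the electrophile that has reacted at the end, dawn
2. part of the electrophile that has reacted at the end, spring
3. what raising the equivalents of scavenger from its lowest to its highest value here does to the part of the electrophile that has reacted (changes below 5 percentage points count as none) (it rises / no change / it falls)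



Here is my ledger for the nucleophile. I take it as the limiting reagent, with one nucleophile per target.

1. Charged in amber: 0.80 equiv per electrophile.
2. Booked to target: the last 3 target readings in amber average 67.8%. They stay flat within about the scatter.
3. Target share, the target made per nucleophile charged: 84.8%.
4. Remainder: 15.2%. Nucleophile was not read, so this entry is my assumption: I book the remainder as spent on a route that makes no target. Electrophile and target still sum to 99.2% in amber's last reading, so I book no electrophile to that route.
5. Carried over: dawn and spring have amber's electrophile and nucleophile charges. If scavenger leaves the share alone, each reaches 67.8%.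

The forecast gives 68% for dawn, 68% for spring and no change. Its ground: “So scavenger mainly affects rate, and has little effect on the end point.” It leans on the same amber plateau as my ledger, so our agreement is no check.

Dawn gives 68.9% and spring 68.4%, so the trend is no change, with a change of −0.49 percentage points. At the end of dawn, 0% of the nucleophile is free while 15.0% of the scavenger remains. Dawn's target share is 86.1%, against the 84.8% read from amber. Homo dimer, at two nucleophile each, holds 13.9% of dawn's nucleophile, and with that entry the books close.

    nucleophile + acid set free ⇌ protonated nucleophile, settled at all times (K = 671 L mol⁻¹)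
    electrophile + acid set free ⇌ idle adduct, settled at all times (K = 1.78 L mol⁻¹)
    electrophile + nucleophile → acid set free + target (k = 0.0307 L mol⁻¹ min⁻¹)
    2 nucleophile → homo dimer (k = 0.00907 L mol⁻¹ min⁻¹)
    acid set free + scavenger → scavenged by-product (k = 0.797 L mol⁻¹ min⁻¹)
    acid set free → by-product carried off (k = 0.00557 min⁻¹)

Now take dawn with 0.480 equiv of nucleophile instead. The target share gives 40.7%. The computed flask holds 43.9% of target, a share of 91.5%, which is higher than the share read from amber.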